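## Retrosynthetic overview

1. Feature (labdane-type numbering): ring A (C1–C5, C10) is a cyclohexane whose adjacent atoms C5 and C10 carry the two side chains trans to each other and are the only stereocentres. C5 is a CH bearing the C6–C7–C8(=O)–CH3 arm; C10 is quaternary, bearing a methyl and the C9(=O)–C11–C15 arm that ends in the allylic acetate.
2. A temporary carbonyl at C1 makes C10 and C5 the α- and β-carbons of 2,4,4-trimethylcyclohex-2-enone. C5–C6 then comes from a copper-catalysed asymmetric conjugate addition of a ketal-masked 3-oxobutylzinc reagent, and C10–C9 from an aldol of the resulting zinc enolate with (E)-6-acetoxy-4-methylhex-4-enal, both in one flask.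
3. Ring A is bought intact as the enone; no ring is formed anywhere in the route.
4. Fragments: the dialkylzinc from 2-(2-bromoethyl)-2-methyl-1,3-dioxolane via its Grignard reagent, which is put on ZnCl2 in two titrated portions (alkylzinc chloride first, then the dialkylzinc); the aldehyde from geranyl acetate by distal epoxidation and HIO4 cleavage.
5. End game: silylate O9, delete the C1 carbonyl by reduction and radical deoxygenation (no ring alkene to reduce selectively, no palladium near the allylic acetate), unmask C9–OH and the C8 ketone with acid, oxidise C9.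

Key step: step 6

Assumption: the enone is taken as purchasable. The face preference known for cyclohexenone with the BINOL/bis(1-phenylethyl)amine phosphoramidite is assumed to carry over, which calls for the (R,S,S) ligand; the (S,R,R) ligand would be used instead if the sense proved reversed. The C9 carbinol and later the C1 carbinol are carried as epimer mixtures because both centres are erased.

## Route

Step 1
Reactants: 1 2-(2-bromoethyl)-2-methyl-1,3-dioxolane
Product: 2 [2-(2-methyl-1,3-dioxolan-2-yl)ethyl]magnesium bromide (THF stock solution, titrated)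
Conditions: Mg turnings (1.5 equiv, I2 crystal), THF, 20–30 °C; decant from excess Mg, titrate
Reagents that add atoms: magnesium, [Mg]
Why: Grignard formation by magnesium insertion into the primary C–Br bond is reliable for this ketal bromide when the temperature is kept below about 30 °C, and titrating the stock solution allows it to be dosed exactly in steps 2 and 3.

Step 2
Reactants: 2 [2-(2-methyl-1,3-dioxolan-2-yl)ethyl]magnesium bromide (first portion, 1.0 equiv)
Product: 3 [2-(2-methyl-1,3-dioxolan-2-yl)ethyl]zinc chloride (THF/Et2O stock solution)
Conditions: ZnCl2 (1.0 equiv, fused, 1 M in Et2O), THF, 0 °C → rt; titrate against I2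
Reagents that add atoms: ZnCl2 (zinc dichloride), Cl[Zn]Cl
Why: Magnesium-to-zinc transmetallation of one equivalent of the Grignard reagent with one equivalent of ZnCl2 stops cleanly at the monoalkylzinc chloride, a storable solution whose titre fixes the amount of Grignard reagent needed in step 3.

Step 3
Reactants: 3 [2-(2-methyl-1,3-dioxolan-2-yl)ethyl]zinc chloride; 2 [2-(2-methyl-1,3-dioxolan-2-yl)ethyl]magnesium bromide (second portion, 1.0 equiv)
Product: 4 bis[2-(2-methyl-1,3-dioxolan-2-yl)ethyl]zinc (halide-free toluene solution)
Conditions: THF/Et2O, 0 °C → rt; 1,4-dioxane, centrifuge under Ar; evaporate, take up in toluene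
Reagents that add atoms: none
Why: A second transmetallation replaces the remaining chloride on zinc with the second alkyl group, and dioxane precipitates the magnesium halides (Schlenk-type removal) to leave a halide-free dialkylzinc, which is needed because magnesium salts and residual Grignard reagent promote racemic background addition in step 6.

Step 4
Reactants: 5 geranyl acetate
Product: 6 6,7-epoxygeranyl acetate (racemic)
Conditions: mCPBA (1.05 equiv), NaHCO3, CH2Cl2, −10 → 0 °C
Reagents that add atoms: mCPBA, O=C(OO)c1cccc(Cl)c1
Why: Prilezhaev epoxidation should pick the electron-rich distal trisubstituted alkene because the proximal one is deactivated by the allylic acetoxy group; the epoxide stereocentre is destroyed in step 5.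

Step 5
Reactants: 6 6,7-epoxygeranyl acetate
Product: 7 (E)-6-acetoxy-4-methylhex-4-enal
Conditions: HIO4·2H2O (1.2 equiv), THF/H2O, 0 °C → rt
Reagents that add atoms: none
Why: Periodic acid opens the epoxide to the glycol (water entering at the tertiary carbon) and cleaves it in a Malaprade-type glycol cleavage to the aldehyde and acetone, leaving the allylic acetate and the E-alkene untouched.

Step 6
Reactants: 8 2,4,4-trimethylcyclohex-2-en-1-one; 4 bis[2-(2-methyl-1,3-dioxolan-2-yl)ethyl]zinc; 7 (E)-6-acetoxy-4-methylhex-4-enal
Product: 10 (2R,3R)-2-[(4E)-6-acetoxy-1-hydroxy-4-methylhex-4-en-1-yl]-2,4,4-trimethyl-3-[2-(2-methyl-1,3-dioxolan-2-yl)ethyl]cyclohexan-1-one (C1-oxo C9-hydroxy C8-ketal form of the target; C9 epimers), via alkylzinc enolate 9 (not isolated)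
Conditions: Cu(OTf)2 (5 mol %), (R,S,S)-phosphoramidite [O,O'-(R)-1,1'-binaphthyl-2,2'-diyl N,N-bis((S)-1-phenylethyl)phosphoramidite] (10 mol %), 4 (1.3 equiv), toluene, −30 → 0 °C; then 7 (1.5 equiv), −40 → −10 °C; aq. NH4Cl at −40 °C
Reagents that add atoms: none
Why: The dialkylzinc reduces Cu(OTf)2 to a monovalent copper–phosphoramidite complex and transfers an alkyl group to it; this alkylcopper π-complexes the enone, adds at the β-carbon C5 through a trivalent copper enolate and reductively eliminates to form C5–C6, leaving the regiodefined alkylzinc enolate 9 with C10 as its nucleophilic carbon. Enolate 9 then adds to aldehyde 7 through a closed six-membered Zimmerman–Traxler-type transition state, forming C10–C9 and the quaternary centre; the closest known reaction type is the copper–phosphoramidite dialkylzinc conjugate addition to cyclohexenones with in situ aldol trapping of the zinc enolate. No ring is closed. C5 is set by the ligand, which selects the enone face (5R); C10 is set by the substrate, because the C5 arm sits pseudoaxial to escape A1,2 strain with the C10 methyl and the aldehyde enters anti to it in a chair-like axial attack, placing C9 trans to C6; C9 is left unassigned since it becomes a carbonyl in step 12. The step needs 1,4- over 1,2-addition (secured by the soft alkylcopper), enolate addition to the aldehyde in preference to alkyl transfer from residual 4 (uncatalysed alkylzinc addition to aldehydes is slow in the cold) and an untouched allylic acetate (a poor leaving group for copper/zinc allylic substitution at these temperatures). The enone is congested at C5 (next to the C4 gem-dimethyl group) and at C10 (methyl), so a raised catalyst loading, halide-free 4 and a long reaction time are planned.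

Step 7
Reactants: 10 aldol adduct
Product: 11 C9 tert-butyldimethylsilyl ether of 10 ((2R,3R) ring configuration retained)
Conditions: TBSOTf (1.5 equiv), 2,6-lutidine (3 equiv), CH2Cl2, −78 → 0 °C
Reagents that add atoms: tert-butyldimethylsilyl triflate, CC(C)(C)[Si](C)(C)OS(=O)(=O)C(F)(F)F
Why: Silyl triflate/lutidine silylation should cap the hindered neopentyl carbinol without generating an alkoxide, so the β-hydroxy ketone cannot undergo retro-aldol, and the ketal and acetate are inert to these conditions; the ether also blocks retro-aldol and distinguishes O9 from O1 in the following steps.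

Step 8
Reactants: 11 C9 silyl ether
Product: 12 C1 alcohol (C1-hydroxy C9-silyloxy C8-ketal; C1 and C9 epimers; C5 and C10 unchanged)
Conditions: NaBH4, EtOH, 0 °C → rt
Reagents that add atoms: none
Why: Borohydride reduction of the cyclohexanone should proceed without touching the acetate or the ketal, and the quaternary C10 excludes β-elimination of the silyloxy group; the new C1 configuration is irrelevant because the centre is deoxygenated in step 10.

Step 9
Reactants: 12 C1 alcohol
Product: 13 C1 O-(imidazol-1-ylthiocarbonyl) derivative of 12
Conditions: 1,1'-thiocarbonyldiimidazole (3 equiv), DMAP (cat.), toluene, 90 °C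
Reagents that add atoms: 1,1'-thiocarbonyldiimidazole, S=C(n1ccnc1)n1ccnc1
Why: Thioacylation with thiocarbonyldiimidazole (first half of a Barton–McCombie deoxygenation) works on hindered secondary alcohols under neutral conditions, avoiding the alkoxide that would invite silyl migration from O9 or acetate cleavage.

Step 10
Reactants: 13 C1 thiocarbonylimidazolide
Product: 14 (2E)-6-[(tert-butyldimethylsilyl)oxy]-3-methyl-6-{(1R,2R)-1,3,3-trimethyl-2-[2-(2-methyl-1,3-dioxolan-2-yl)ethyl]cyclohexyl}hex-2-en-1-yl acetate (C9 epimers)
Conditions: Bu3SnH (2 equiv, 0.2 M), AIBN (cat.), toluene, 100 °C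
Reagents that add atoms: none
Why: Barton–McCombie radical deoxygenation replaces C1–O by C1–H; at this stannane concentration the secondary C1 radical should be quenched faster than it can cyclise onto the remote trisubstituted alkene, and the allylic acetate, ketal, silyl ether and the C5/C10 centres are not involved.

Step 11
Reactants: 14 C1-deoxy silyl ether ketal
Product: 15 (2E)-6-hydroxy-3-methyl-6-[(1R,2R)-1,3,3-trimethyl-2-(3-oxobutyl)cyclohexyl]hex-2-en-1-yl acetate (C9 epimers)
Conditions: 48% aq. HF/MeCN (1:19), 0 °C → rt
Reagents that add atoms: water, O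
Why: Aqueous HF in acetonitrile should cleave the hindered silyl ether and hydrolyse the dioxolane in one operation, while the acetate ester is stable to dilute aqueous acid at room temperature.

Step 12
Reactants: 15 C9 hydroxy C8 ketone
Product: 16 (2E)-3-methyl-6-oxo-6-[(1R,2R)-1,3,3-trimethyl-2-(3-oxobutyl)cyclohexyl]hex-2-en-1-yl acetate (target)
Conditions: Dess–Martin periodinane (1.5 equiv), NaHCO3, CH2Cl2, 0 °C → rt
Reagents that add atoms: none
Why: Dess–Martin oxidation of the secondary carbinol under buffered neutral conditions should converge both C9 epimers on the ketone; C10 is quaternary and C5 is not α to any carbonyl, so neither stereocentre can epimerise.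

## Compound list

1 | 2-(2-bromoethyl)-2-methyl-1,3-dioxolane | CC1(CCBr)OCCO1 | starting material
2 | [2-(2-methyl-1,3-dioxolan-2-yl)ethyl]magnesium bromide | CC1(CC[Mg]Br)OCCO1 | intermediate
3 | [2-(2-methyl-1,3-dioxolan-2-yl)ethyl]zinc chloride | CC1(CC[Zn]Cl)OCCO1 | intermediate
4 | bis[2-(2-methyl-1,3-dioxolan-2-yl)ethyl]zinc | CC1(CC[Zn]CCC2(C)OCCO2)OCCO1 | intermediate
5 | geranyl acetate | CC(C)=CCC/C(C)=C/COC(C)=O | starting material
6 | 6,7-epoxygeranyl acetate, (2E)-5-(3,3-dimethyloxiran-2-yl)-3-methylpent-2-en-1-yl acetate (racemic) | CC1(C)OC1CC/C(C)=C/COC(C)=O | intermediate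
7 | (E)-6-acetoxy-4-methylhex-4-enal | O=CCC/C(C)=C/COC(C)=O | intermediate
8 | 2,4,4-trimethylcyclohex-2-en-1-one | CC1=CC(C)(C)CCC1=O | starting material
9 | alkylzinc enolate from conjugate addition (C5 set, enolate carbon C10; not isolated) | CC1(CC[C@@H]2C(C)(C)CCC(O[Zn]CCC3(C)OCCO3)=C2C)OCCO1 | intermediate
10 | (2R,3R)-2-[(4E)-6-acetoxy-1-hydroxy-4-methylhex-4-en-1-yl]-2,4,4-trimethyl-3-[2-(2-methyl-1,3-dioxolan-2-yl)ethyl]cyclohexan-1-one (C9 epimers) | CC1(CC[C@@H]2C(C)(C)CCC(=O)[C@@]2(C)C(O)CC/C(C)=C/COC(C)=O)OCCO1 | intermediate
11 | C9 tert-butyldimethylsilyl ether of 10 | CC1(CC[C@@H]2C(C)(C)CCC(=O)[C@@]2(C)C(O[Si](C)(C)C(C)(C)C)CC/C(C)=C/COC(C)=O)OCCO1 | intermediate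
12 | C1 alcohol from 11 (C1 and C9 epimers; C5/C10 geometry of 10) | CC1(CC[C@@H]2C(C)(C)CCC(O)[C@@]2(C)C(O[Si](C)(C)C(C)(C)C)CC/C(C)=C/COC(C)=O)OCCO1 | intermediate
13 | C1 O-(imidazol-1-ylthiocarbonyl) derivative of 12 | CC1(CC[C@@H]2C(C)(C)CCC(OC(=S)n3ccnc3)[C@@]2(C)C(O[Si](C)(C)C(C)(C)C)CC/C(C)=C/COC(C)=O)OCCO1 | intermediate
14 | (2E)-6-[(tert-butyldimethylsilyl)oxy]-3-methyl-6-{(1R,2R)-1,3,3-trimethyl-2-[2-(2-methyl-1,3-dioxolan-2-yl)ethyl]cyclohexyl}hex-2-en-1-yl acetate (C9 epimers) | CC1(CC[C@@H]2C(C)(C)CCC[C@@]2(C)C(O[Si](C)(C)C(C)(C)C)CC/C(C)=C/COC(C)=O)OCCO1 | intermediate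
15 | (2E)-6-hydroxy-3-methyl-6-[(1R,2R)-1,3,3-trimethyl-2-(3-oxobutyl)cyclohexyl]hex-2-en-1-yl acetate (C9 epimers) | CC(=O)CC[C@@H]1C(C)(C)CCC[C@@]1(C)C(O)CC/C(C)=C/COC(C)=O | intermediate
16 | (2E)-3-methyl-6-oxo-6-[(1R,2R)-1,3,3-trimethyl-2-(3-oxobutyl)cyclohexyl]hex-2-en-1-yl acetate | CC(=O)CC[C@@H]1C(C)(C)CCC[C@@]1(C)C(=O)CC/C(C)=C/COC(C)=O | target

## Step count and risks

Total steps: 12. Longest linear sequence: 10 steps (bromide 1 through steps 1–3 and 6–12 to 16).

Steps most likely to fail:

1. Step 6. The conjugate addition may stall at the doubly hindered β-carbon C5, face selectivity may erode if traces of magnesium halide survive, and the congested tetrasubstituted zinc enolate may add sluggishly or reversibly to the aldehyde. Fallback, setting out from enone 8 (with Grignard reagent 2 and aldehyde 7) and returning at 10: the two bond formations are separated and run with more reactive metals. Enone 8 is treated with Grignard reagent 2 under Cu(OTf)2 and a chiral N-heterocyclic carbene ligand in Et2O at low temperature, a system known for α-substituted cyclic enones, to give the bromomagnesium enolate F1. This is silylated in the flask with Me3SiCl/Et3N to the trimethylsilyl enol ether F2, which is isolated so that its enantiopurity can be checked. MeLi in THF at 0 °C then releases the regiodefined lithium enolate F3, and aldehyde 7 at −78 °C followed by a cold NH4Cl quench should give 10.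

2. Step 9. Thioacylation of the neopentyl C1 hydroxyl, flanked by quaternary C10 and its silyloxy-bearing arm, may be too slow, and forcing it may trigger silyl migration from O9 to O1. Fallback, setting out from ketone 11 and returning at 14: the carbonyl is removed through its enol derivative instead of the alcohol. KN(SiMe3)2 and PhNTf2 in THF at −78 °C give the enol triflate F4 (only C2 can be enolised, and the ketone is more acidic than the acetate). Pd(OAc)2/PPh3 with Bu3N and HCO2H in DMF at room temperature reduces it to the C1=C2 ring alkene F5; oxidative addition of the vinyl triflate should outrun ionisation of the trisubstituted allylic acetate at this temperature. H2 over RhCl(PPh3)3 in benzene then saturates the disubstituted ring alkene in preference to the trisubstituted side-chain alkene, giving 14.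

3. Step 11. The hindered silyl ether may cleave incompletely under acid mild enough for the allylic acetate, or prolonged acid may ionise and remove the allylic acetate. Fallback, setting out from 14 and returning at 16: the three operations are run separately and the ketal is kept to the end. Bu4NF buffered with AcOH in warm THF gives the C9 alcohol F6 with the ketal intact. Dess–Martin periodinane oxidises it to the C9 ketone F7. Pyridinium p-toluenesulfonate in wet acetone at 40 °C then hydrolyses the ketal to give 16.

## Further compounds

F1 | step 6 | bromomagnesium enolate of the conjugate adduct | CC1(CC[C@@H]2C(C)(C)CCC(O[Mg]Br)=C2C)OCCO1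
F2 | step 6 | trimethylsilyl enol ether of the conjugate adduct | CC1(CC[C@@H]2C(C)(C)CCC(O[Si](C)(C)C)=C2C)OCCO1
F3 | step 6 | lithium enolate of the conjugate adduct | CC1(CC[C@@H]2C(C)(C)CCC(O[Li])=C2C)OCCO1
F4 | step 9 | C1 enol triflate of 11 | CC1(CC[C@@H]2C(C)(C)CC=C(OS(=O)(=O)C(F)(F)F)[C@@]2(C)C(O[Si](C)(C)C(C)(C)C)CC/C(C)=C/COC(C)=O)OCCO1
F5 | step 9 | C1=C2 ring alkene | CC1(CC[C@@H]2C(C)(C)CC=C[C@@]2(C)C(O[Si](C)(C)C(C)(C)C)CC/C(C)=C/COC(C)=O)OCCO1
F6 | step 11 | C9 alcohol with C8 ketal intact | CC1(CC[C@@H]2C(C)(C)CCC[C@@]2(C)C(O)CC/C(C)=C/COC(C)=O)OCCO1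
F7 | step 11 | C9 ketone with C8 ketal intact | CC1(CC[C@@H]2C(C)(C)CCC[C@@]2(C)C(=O)CC/C(C)=C/COC(C)=O)OCCO1
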